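**Plan**

Retrosynthesis: the epoxide (C13–O, C14–O) is removed first. C14 is then taken out of ring C by cutting C14–C15 and C14–C13 (C14 is a dibromocarbene carbon), which leaves a seven-membered enol ether. That ring is cut at C15=C13 (metathesis) and O–C15 (vinyl ether), the isopropenyl group goes back to a δ-lactone (Wittig, MeLi), the bromodecalin lactone to an acyclic trienoic acid (C3–Br, C4–C5, C9–C10, C8–O in one cascade), and the acid to farnesyl bromide plus acetate (C11–C12).
Forward: the chain is joined (step 1), rings A and B and the δ-lactone form together (step 2), the lactone is resolved and opened, the oxepene is closed (step 7), a cyclopropane is fused on (step 8) and opened so that ring C grows from seven to eight members (step 9). The vinylic Br at C14 and then the OMe at C15 are removed, and the epoxide is added last.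
Enabling feature: in the oxocane ring C (O–C15–C14–C13–C12–C11–C9–C8), C14 lies between C15, which is bonded to the ring oxygen and can carry oxocarbenium character, and the methyl-bearing C13, so C14 can be inserted into the C15=C13 bond of a seven-membered enol ether.
Stereochemistry: C3, C5, C8, C9 and C10 are set relative to one another by the chair–chair anti addition of the cascade and made absolute by chromatographic resolution of the lactone; C13 and C14 come from a Shi epoxidation of the ring-cis alkene on its exo face.

Key step: step 9

Assumption: labdane numbering is used (C16 is the methyl on C13, C17 that on C8). The SMILES is read as (3R,5S,8S,9S,10R,13S,14R), a decalin antipodal to that of sclareolide, so the configuration must be made and cannot come from that chiral pool.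

Step 1
Reactants: 1 (2E,6E)-farnesyl bromide; 2 acetic acid
Product: 4 (4E,8E)-5,9,13-trimethyltetradeca-4,8,12-trienoic acid, via dilithium acetate 3 (not isolated)
Conditions: LiN(iPr)2 (2.2 equiv), AcOH, THF–DMPU, 0 → 40 °C; then 1, 0 → 23 °C; aq. HCl
Reagents that add atoms: acetic acid 2, CC(=O)O
Why: C-alkylation of the acetic acid dianion by the primary allylic bromide is an SN2 reaction that adds the two-carbon acid terminus (bond C11–C12) without touching the two E-alkenes, and no stereocentre is formed.

Step 2
Reactants: 4 (4E,8E)-5,9,13-trimethyltetradeca-4,8,12-trienoic acid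
Product: 5 racemic (3R*,5S*,8S*,9S*,10R*)-3-bromo-8,13-epoxy-14,15,16-trinorlabdan-13-one
Conditions: BDSB (Et2SBr·SbCl5Br, 1.1 equiv), MeNO2, −25 °C, 10 min; aq. Na2SO3/NaHCO3
Reagents that add atoms: bromodiethylsulfonium bromopentachloroantimonate, CC[S+](Br)CC.Cl[Sb-](Cl)(Cl)(Cl)(Cl)Br
Why: in this bromonium-initiated cation–olefin polycyclisation terminated by the carboxyl oxygen (a bromolactonising polyene cyclisation), Br+ adds to the terminal trisubstituted alkene and anti addition across each E-alkene through a chair–chair array should place Br at C3 equatorial, fuse the decalin trans (C5, C10) and set the C9 side chain and the C8–O bond equatorial in one relative sense, the product being racemic because the reagent is achiral.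

Step 3
Reactants: 5 racemic (3R*,5S*,8S*,9S*,10R*)-3-bromo-8,13-epoxy-14,15,16-trinorlabdan-13-one
Product: 6 (3R,5S,8S,9S,10R)-3-bromo-8,13-epoxy-14,15,16-trinorlabdan-13-one
Conditions: preparative SFC, amylose tris(3,5-dimethylphenylcarbamate) phase, CO2/MeOH, 35 °C
Reagents that add atoms: none
Why: a carboxyl-terminated bromonium polycyclisation of high enantioselectivity not being established, the enantiomers of the rigid lactone are parted by chromatography on a polysaccharide carbamate chiral phase (no bond is made), the (3R,5S,8S,9S,10R) fraction being assigned by anomalous-dispersion X-ray diffraction on bromine, which fixes the absolute configuration of all five ring stereocentres for the rest of the route.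

Step 4
Reactants: 6 (3R,5S,8S,9S,10R)-3-bromo-8,13-epoxy-14,15,16-trinorlabdan-13-one; 7 methyllithium
Product: 9 (3R,5S,8S,9S,10R)-3-bromo-8-hydroxy-14,15-dinorlabdan-13-one, via lithium hemiketalate 8 (not isolated)
Conditions: MeLi (1.2 equiv), THF, −78 °C; sat. aq. NH4Cl, −78 → 0 °C; crude taken on
Reagents that add atoms: methyllithium 7, [Li]C
Why: nucleophilic addition of MeLi to the δ-lactone stops at the lithium hemiketalate 8, which is stable at −78 °C and gives the δ-hydroxy methyl ketone (in equilibrium with its cyclic hemiketal) on protonation, while the hindered equatorial C3 bromide neither exchanges nor eliminates at this temperature and no stereocentre changes.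

Step 5
Reactants: 9 (3R,5S,8S,9S,10R)-3-bromo-8-hydroxy-14,15-dinorlabdan-13-one; 10 methyltriphenylphosphonium bromide
Product: 12 (3R,5S,8S,9S,10R)-3-bromo-15-norlabd-13-en-8-ol, via methylenetriphenylphosphorane 11 (not isolated)
Conditions: Ph3PCH3Br (3.5 equiv), KOtBu (3.3 equiv), THF, 0 °C; then 9, 0 → 45 °C
Reagents that add atoms: methyltriphenylphosphonium bromide 10, C[P+](c1ccccc1)(c1ccccc1)c1ccccc1.[Br-]
Why: in this Wittig methylenation excess ylide first deprotonates the tertiary alcohol, the hemiketalate reopens under the basic conditions and the methyl ketone becomes the isopropenyl group, with no stereocentre affected.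

Step 6
Reactants: 12 (3R,5S,8S,9S,10R)-3-bromo-15-norlabd-13-en-8-ol; 13 vinyl acetate
Product: 14 (3R,5S,8S,9S,10R)-3-bromo-8-(ethenyloxy)-15-norlabd-13-ene
Conditions: vinyl acetate (5 equiv), [Ir(cod)Cl]2 (2 mol %), Na2CO3 (0.6 equiv), toluene, 100 °C
Reagents that add atoms: vinyl acetate 13, CC(=O)OC=C
Why: iridium-catalysed transfer vinylation from vinyl acetate (alkoxide addition to the coordinated vinyl ester, then β-acetoxy elimination) is suited to hindered tertiary alcohols, the carbonate keeps the medium basic so that the acid-labile tertiary vinyl ether survives, and C8 keeps its configuration because the C8–O bond is not broken.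

Step 7
Reactants: 14 (3R,5S,8S,9S,10R)-3-bromo-8-(ethenyloxy)-15-norlabd-13-ene
Product: 15 (3R,5S,8S,9S,10R)-3-bromo-8,15-epoxy-14-norlabd-13(15)-ene (seven-membered enol ether O–C15H=C13(CH3)–C12–C11–C9–C8)
Conditions: Mo(=CHCMe2Ph)(=N-2,6-iPr2C6H3)[OCMe(CF3)2]2 (15 mol %), toluene (5 mM), 60 °C, argon sparge
Reagents that add atoms: none
Why: in this ring-closing olefin metathesis between the vinyl ether and the 1,1-disubstituted alkene the Schrock molybdenum alkylidene tolerates enol ethers and forms trisubstituted alkenes, the gauche O8/C11 arrangement on the rigid trans-decalin holds the two alkenes close, and loss of ethylene drives closure of the seven-membered enol ether.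

Step 8
Reactants: 15 (3R,5S,8S,9S,10R)-3-bromo-8,15-epoxy-14-norlabd-13(15)-ene; 16 bromoform
Product: 18 (3R,5S,8S,9S,10R,13R,15S)-3,14,14-tribromo-8,15-epoxy-13,15-cyclolabdane (8,8-dibromo-2-oxabicyclo[5.1.0]octane unit), via dibromocarbene 17 (not isolated)
Conditions: CHBr3 (3 equiv), 50% aq. NaOH, BnEt3NCl (5 mol %), CH2Cl2, 0 °C; crude 18 used at once
Reagents that add atoms: bromoform 16, BrC(Br)Br
Why: dibromocarbene generated under phase-transfer conditions adds in a concerted, stereospecific [2+1] cycloaddition to the electron-rich enol ether, the only alkene present, giving a necessarily cis-fused cyclopropane, mainly on the face anti to the axial C8 methyl group (13R,15S), the other face isomer being equally usable because both carry a bromine syn to the ring and give cation 20 in step 9.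

Step 9
Reactants: 18 (3R,5S,8S,9S,10R,13R,15S)-3,14,14-tribromo-8,15-epoxy-13,15-cyclolabdane; 19 methanol
Product: 21 (3R,5S,8S,9S,10R,13E)-3,14-dibromo-15-methoxy-8,15-epoxylabd-13-ene (ring-cis alkene; C15 epimer mixture), via oxocarbenium ion 20 (not isolated)
Conditions: K2CO3 (3 equiv), MeOH, 65 °C
Reagents that add atoms: methanol 19, CO
Why: On heating in methanol the C14–Br bond that lies syn to the oxepane ring ionises while the C13–C15 cyclopropane bond opens in a disrotatory sense (the two-electron electrocyclic opening of a cyclopropyl cation, here pushed by a lone pair of the ring oxygen), which releases the three-ring strain and gives the bromoallyl cation 20, an oxocarbenium ion at C15, that methanol captures at C15 while K2CO3 binds the HBr. The closest known reaction type is the ring expansion of gem-dihalocyclopropanes fused to cyclic enol ethers, as in the conversion of cyclopropanated glycals into 2-bromo-oxepine glycosides, here used one ring size higher. Ring C reaches eight members by this ring enlargement, that is by cleavage of the bond shared by the three- and seven-membered rings and not by an end-to-end cyclisation, and no skeletal bond is formed, both bonds to C14 dating from step 8. The only new stereocentre is the acetal carbon C15, which is expected as an epimer mixture (attack on either face of the planar cation) and is erased in step 11, whereas the C13=C14 geometry is fixed as ring-cis (formally E, since Br outranks C15) because O and C12, being cis to the departing bromide, turn inward. The step needs departure of the syn and not the anti bromide, since a ring of this size could in principle accept the outward rotation that leads to a ring-trans alkene, and it needs capture at C15 and not at C13: the first should be secured because only the inward mode lets the oxygen lone pair conjugate with a planar cation and lets the C13 methyl group turn outward, and because no silver salt is present to pull off the more exposed anti bromide, the second because the positive charge resides mainly on the oxygen-bearing terminus. The equatorial, neopentyl-type C3 bromide has neither an antiperiplanar hydrogen nor any such assistance and should pass through unchanged.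

Step 10
Reactants: 21 (3R,5S,8S,9S,10R,13E)-3,14-dibromo-15-methoxy-8,15-epoxylabd-13-ene
Product: 22 (3R,5S,8S,9S,10R,13Z)-3-bromo-15-methoxy-8,15-epoxylabd-13-ene (ring-cis alkene; C15 epimer mixture)
Conditions: Pd(OAc)2 (10 mol %), PPh3 (20 mol %), HCO2Na (3 equiv), DMF, 80 °C
Reagents that add atoms: none
Why: palladium-catalysed formate hydrogenolysis of the vinyl bromide (oxidative addition of zerovalent palladium to the sp2 C14–Br bond, bromide–formate exchange, loss of CO2 and C–H reductive elimination with retention of alkene geometry) should be selective because phosphine-ligated zerovalent palladium does not insert into the unactivated, neopentyl-type sp3 C3–Br bond under these conditions, and the mixed acetal is inert to the weakly basic formate medium.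

Step 11
Reactants: 22 (3R,5S,8S,9S,10R,13Z)-3-bromo-15-methoxy-8,15-epoxylabd-13-ene
Product: 24 (3R,5S,8S,9S,10R,13Z)-3-bromo-8,15-epoxylabd-13-ene, via debrominated oxocarbenium ion 23 (not isolated)
Conditions: Et3SiH (3 equiv), BF3·OEt2 (1.5 equiv), CH2Cl2, −78 → −40 °C
Reagents that add atoms: none
Why: in this ionic hydrogenation of the allylic acetal BF3·OEt2 removes methoxide to give the bromine-free allyl oxocarbenium ion 23 and Et3SiH delivers hydride to its oxygen-bearing terminus C15 (the end that carries most of the positive charge and the less hindered one, C13 being fully substituted), which erases the C15 stereocentre and should leave the ring-cis alkene in place and the tertiary C8–O bond intact at low temperature.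

Step 12
Reactants: 24 (3R,5S,8S,9S,10R,13Z)-3-bromo-8,15-epoxylabd-13-ene
Product: 25 (3R,5S,8S,9S,10R,13S,14R)-3-bromo-8,15:13,14-diepoxylabdane (CNP0311742.1)
Conditions: Shi ketone from D-fructose (0.3 equiv), KHSO5 (as 2KHSO5·KHSO4·K2SO4), K2CO3, Bu4NHSO4, MeCN/CH2(OMe)2–aq. Na2B4O7/Na2EDTA buffer (pH 10.5), 0 °C
Reagents that add atoms: potassium peroxymonosulfate, [K+].[O-]S(=O)(=O)OO
Why: in this Shi epoxidation the chiral dioxirane reacts through a spiro transition state with the single vinylic hydrogen (on C14) in the sterically demanding quadrant of the catalyst, which should deliver oxygen to the face that gives the 13S,14R epoxide, a face that on models is also the exo face of the ring-cis alkene turned away from the decalin, so that catalyst and substrate preferences are expected to reinforce each other, and oxygen transfer is syn-stereospecific so that C12 and C15 stay cis.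

**Compound list**

1 | (2E,6E)-farnesyl bromide | CC(C)=CCC/C(C)=C/CC/C(C)=C/CBr | starting material
2 | acetic acid | CC(=O)O | starting material
3 | dilithium acetate (acetic acid dianion) | [Li+].[Li+].[CH2-]C(=O)[O-] | intermediate
4 | (4E,8E)-5,9,13-trimethyltetradeca-4,8,12-trienoic acid | CC(C)=CCC/C(C)=C/CC/C(C)=C/CCC(=O)O | intermediate
5 | racemic (3R*,5S*,8S*,9S*,10R*)-3-bromo-8,13-epoxy-14,15,16-trinorlabdan-13-one; trans-decalin, Br and lactone O equatorial; SMILES shows one enantiomer of the racemate | CC1(C)[C@H](Br)CC[C@]2(C)[C@@H]1CC[C@]1(C)OC(=O)CC[C@@H]21 | intermediate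
6 | (3R,5S,8S,9S,10R)-3-bromo-8,13-epoxy-14,15,16-trinorlabdan-13-one | CC1(C)[C@H](Br)CC[C@]2(C)[C@@H]1CC[C@]1(C)OC(=O)CC[C@@H]21 | intermediate
7 | methyllithium | [Li]C | starting material
8 | lithium (3R,5S,8S,9S,10R)-3-bromo-8,13-epoxy-14,15-dinorlabdan-13-olate (cyclic hemiketalate, C13 undefined) | CC1(C)[C@H](Br)CC[C@]2(C)[C@@H]1CC[C@]1(C)OC(C)([O-])CC[C@@H]21.[Li+] | intermediate
9 | (3R,5S,8S,9S,10R)-3-bromo-8-hydroxy-14,15-dinorlabdan-13-one | CC1(C)[C@H](Br)CC[C@]2(C)[C@@H]1CC[C@](C)(O)[C@H]2CCC(C)=O | intermediate
10 | methyltriphenylphosphonium bromide | C[P+](c1ccccc1)(c1ccccc1)c1ccccc1.[Br-] | starting material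
11 | methylenetriphenylphosphorane | C=P(c1ccccc1)(c1ccccc1)c1ccccc1 | intermediate
12 | (3R,5S,8S,9S,10R)-3-bromo-15-norlabd-13-en-8-ol (C13 isopropenyl) | CC1(C)[C@H](Br)CC[C@]2(C)[C@@H]1CC[C@](C)(O)[C@H]2CCC(C)=C | intermediate
13 | vinyl acetate | CC(=O)OC=C | starting material
14 | (3R,5S,8S,9S,10R)-3-bromo-8-(ethenyloxy)-15-norlabd-13-ene | CC1(C)[C@H](Br)CC[C@]2(C)[C@@H]1CC[C@](C)(OC=C)[C@H]2CCC(C)=C | intermediate
15 | (3R,5S,8S,9S,10R)-3-bromo-8,15-epoxy-14-norlabd-13(15)-ene (tricyclic oxepene) | CC1(C)[C@H](Br)CC[C@]2(C)[C@@H]1CC[C@]1(C)OC=C(C)CC[C@@H]21 | intermediate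
16 | bromoform | BrC(Br)Br | starting material
17 | dibromocarbene | Br[C]Br | intermediate
18 | (3R,5S,8S,9S,10R,13R,15S)-3,14,14-tribromo-8,15-epoxy-13,15-cyclolabdane (cis-fused dibromocyclopropane, anti to C17) | CC1(C)[C@H](Br)CC[C@]2(C)[C@@H]1CC[C@]1(C)O[C@@H]3C(Br)(Br)[C@]3(C)CC[C@@H]21 | intermediate
19 | methanol | CO | starting material
20 | ring-cis 14-bromo oxocarbenium ion (C15=O+; cation only) | CC1(C)[C@H](Br)CC[C@]2(C)[C@@H]1CC[C@]1(C)[O+]=C/C(Br)=C(C)\CC[C@@H]21 | intermediate
21 | (3R,5S,8S,9S,10R,13E)-3,14-dibromo-15-methoxy-8,15-epoxylabd-13-ene (ring-cis; C15 epimer mixture, C15 undefined) | CC1(C)[C@H](Br)CC[C@]2(C)[C@@H]1CC[C@]1(C)OC(OC)/C(Br)=C(C)\CC[C@@H]21 | intermediate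
22 | (3R,5S,8S,9S,10R,13Z)-3-bromo-15-methoxy-8,15-epoxylabd-13-ene (ring-cis; C15 epimer mixture, C15 undefined) | CC1(C)[C@H](Br)CC[C@]2(C)[C@@H]1CC[C@]1(C)OC(OC)/C=C(C)\CC[C@@H]21 | intermediate
23 | ring-cis debrominated oxocarbenium ion (C15=O+, C14–H; cation only) | CC1(C)[C@H](Br)CC[C@]2(C)[C@@H]1CC[C@]1(C)[O+]=C/C=C(C)\CC[C@@H]21 | intermediate
24 | (3R,5S,8S,9S,10R,13Z)-3-bromo-8,15-epoxylabd-13-ene | CC1(C)[C@H](Br)CC[C@]2(C)[C@@H]1CC[C@]1(C)OC/C=C(C)\CC[C@@H]21 | intermediate
25 | (3R,5S,8S,9S,10R,13S,14R)-3-bromo-8,15:13,14-diepoxylabdane | CC1(C)[C@H](Br)CC[C@]2(C)[C@@H]1CC[C@]1(C)OC[C@H]3O[C@@]3(C)CC[C@@H]21 | target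

Total step count: 12. Longest linear sequence: 12 steps, from 1.

**Steps most likely to fail**

Step 7. The molybdenum alkylidene may be held on the vinyl ether as a poorly reactive alkoxy-substituted alkylidene and fail to engage the hindered 1,1-disubstituted alkene, or the tertiary vinyl ether may not form cleanly in step 6. The fallback sets out from ketone 9 and returns at oxepene 15, closing the ring through the C8–O–C15 bond. Wittig reaction of 9 with Ph3P=CHOMe (from [Ph3PCH2OMe]Cl and KOtBu, THF) should give the methyl enol ether F1. A trace of pyridinium p-toluenesulfonate in CH2Cl2 over 4 Å molecular sieves should let the tertiary C8 hydroxyl add to the protonated enol ether and close the seven-membered cyclic methyl acetal F2. TMSOTf/iPr2NEt (CH2Cl2, 0 °C) then removes the exocyclic methoxy group and deprotonates C13 to give 15. Neither the vinylation nor a metathesis catalyst is needed.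

Step 9. The anti bromide may leave with outward rotation, which would lead to a ring-trans alkene, or the cation may lose a proton before methanol captures it. The fallback sets out from alcohol 12 and returns at oxocene 24. O-allylation (KH, allyl bromide, THF, 0 → 23 °C) gives the allyl ether F3. Ring-closing metathesis with the second-generation Grubbs catalyst (H2IMes)(PCy3)Cl2Ru=CHPh in dilute toluene at 80 °C then closes ring C at full size with the ring-cis C13=C14 alkene in place. This gives up the ring enlargement but relies only on medium-ring ether metathesis and rejoins the route before the epoxidation.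

Step 12. Oxygen may be delivered to the endo face if the ring conformation overrides the catalyst. The fallback sets out from 24 and returns at 25 and reaches the opposite face by two inversions. NBS in THF/H2O at 0 °C forms the bromonium ion on the exposed face and water opens it anti at the tertiary C13 to give the bromohydrin F4. K2CO3 in MeOH closes the epoxide with inversion at C14, so the oxygen ends on the face opposite to the one an electrophile attacks directly.

Further compounds
F1 | step 7 | (3R,5S,8S,9S,10R)-3-bromo-15-methoxy-14-norlabd-13(15)-en-8-ol (E/Z mixture, geometry undefined) | CC1(C)[C@H](Br)CC[C@]2(C)[C@@H]1CC[C@](C)(O)[C@H]2CCC(C)=COC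
F2 | step 7 | (3R,5S,8S,9S,10R)-3-bromo-15-methoxy-8,15-epoxy-14-norlabdane (epimers at C13 and C15, undefined) | CC1(C)[C@H](Br)CC[C@]2(C)[C@@H]1CC[C@]1(C)OC(OC)C(C)CC[C@@H]21
F3 | step 9 | (3R,5S,8S,9S,10R)-3-bromo-8-(prop-2-enyloxy)-15-norlabd-13-ene | CC1(C)[C@H](Br)CC[C@]2(C)[C@@H]1CC[C@](C)(OCC=C)[C@H]2CCC(C)=C
F4 | step 12 | (3R,5S,8S,9S,10R,13S,14S)-3,14-dibromo-8,15-epoxylabdan-13-ol | CC1(C)[C@H](Br)CC[C@]2(C)[C@@H]1CC[C@]1(C)OC[C@H](Br)[C@@](C)(O)CC[C@@H]21
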